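**Pace first.** You have no constants yet, so read a pace from the runs. The summer, midnight and winter runs reach 22%, 26% and 24% target at 2.50 h, a mean of 0.0960 h⁻¹ as a fraction of the charge.

| setting | summer | midnight | winter | flask |
|---|---|---|---|---|
| starting material | 28 mM | 28 mM | 28 mM | 28 mM |
| second substrate | 0.80 equiv | 1.8 equiv | 1.2 equiv | 1.20 equiv |
| free enzyme | 0.02 mol% | 0.02 mol% | 0.02 mol% | 0.02 mol% |
| added ligand | 3.2 µM | 3.2 µM | 6.4 µM | 3.2 µM |
| remark | run made earlier | run made earlier | run made earlier |  |

| run | time / h | target / % | starting material / % |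
|---|---|---|---|
| summer | 0.417 | 2 | 95 |
| summer | 0.833 | 12 | 89 |
| summer | 1.33 | 14 | 83 |
| summer | 1.50 | 16 | 85 |
| summer | 2.00 | 19 | 79 |
| summer | 2.50 | 22 | 75 |
| midnight | 0.200 | 6 | 97 |
| midnight | 0.333 | 3 | 98 |
| midnight | 0.500 | 7 | 91 |
| midnight | 0.833 | 9 | 87 |
| midnight | 1.33 | 17 | 82 |
| midnight | 2.50 | 26 | 69 |
| winter | 0.200 | 1 | 98 |
| winter | 0.667 | 8 | 96 |
| winter | 1.00 | 13 | 86 |
| winter | 1.50 | 17 | 86 |
| winter | 2.50 | 24 | 77 |

(readings scatter by 2 percentage points)

- no earlier run changes the charge of free enzyme; that part of a forecast is a guess

- apparent order in free enzyme when 50% of the starting material are converted (percent change of the rate of making target for one percent more free enzyme charged)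
- factor on the rate of making target when 50% of the starting material are converted if free enzyme is charged twice over

**Fast rung.** One round per enzyme takes 7.50 s, far shorter than the first reading at 0.200 h, so the readings follow a round already running.

**Slow rung.** Define the pace time 5.21 h as the conversion looked at, divided by that pace. It is longer than the runs, and 50% lies above the highest target reading, so you are extrapolating. With straight scaling, twice the enzyme cuts the pace time to 2.60 h. Any loss running on its own clock then has less time to act. My own figures are order one and factor two, leaning upward.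

**The forecast.** It gives order 1 (0.7 to 1.4) and factor 2 (1.6 to 2.7): “The default is therefore simple first order in enzyme.”

**The result.** The flask gives order 2.5 and factor 3.28, the order lying above the forecast's range.

    first complex → loaded enzyme + first product (k = 2200 h⁻¹)
    free enzyme + added ligand ⇌ idle complex (K = 5.20 × 10⁵ L mol⁻¹, k = 2.40 × 10⁵ L mol⁻¹ h⁻¹)
    second complex → free enzyme + target (k = 3700 h⁻¹)
    starting material + free enzyme ⇌ first complex (K = 50.0 L mol⁻¹, k = 5.80 × 10⁵ L mol⁻¹ h⁻¹)
    second substrate → decomposed reagent (k = 0.150 h⁻¹)
    second substrate + loaded enzyme ⇌ second complex (K = 30.0 L mol⁻¹, k = 4.20 × 10⁵ L mol⁻¹ h⁻¹)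

**Reagent clock.** The flask reaches 50% at 6.34 h, where the order in second substrate is 2.2. The pace time of 5.21 h is shorter than that. Decomposition has the rate constant 0.15 h⁻¹; counted without the other use of second substrate, it leaves 45.8% of the second substrate over the pace time and 38.6% over the 6.34 h this flask takes.

All runs were computed with constants of no real substance; noise was put on by code.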